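**Conventions.** Atoms are numbered along the SMILES of target 37 as written in the compound list: C1–C2 (ethyl), C3, C4, O5, C6(=O7), C8 (C9 methyl), C10, C11(=O12), C13, C14, C15, C16, C17 (C18 methyl), C19(=O20), O21, N22, C23–C26, C27, C28(=O29). Ring A = N22, C14, C13, C11, C10, C4, C3, C27, C28; ring B = N22, C23–C27, C28; ring C = C4, O5, C6, C8, C10. TBS = tert-butyldimethylsilyl, TBDPS = tert-butyldiphenylsilyl, PMB = 4-methoxybenzyl.

**Assumption.** The commercial N-Boc methyl ester of cis-4-hydroxy-L-proline (1) and (R)-3-bromo-2-methylpropan-1-ol (4) are taken as the chiral starting materials.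

## The problem

Target 37 is a nine-membered lactam (ring A) whose amide N22–C28 is shared with a seven-membered lactam (ring B), so ring A must hold a transoid amide. A γ-lactone (ring C) is cis-fused to ring A at C4–C10, and an α-methyl-γ-butyrolactone hangs from C14. Of the eight stereocentres, five (C27, C3, C4, C10, C8) sit on or next to the medium ring, where acyclic models are unreliable; they have to be set by chirality transfer or by the shape of a ring that already exists. C14 can come from the chiral pool and can control C10 while that carbon is still part of a pyrrolidine; C10 can then hand its chirality to C27 and C3. The C11 oxygen, which ends as a ketone, is available as a temporary stereocentre to steer first C10 and later C4; C4 in turn can control C10 and C8 on the lactone; C14 can control C15, and C17 can be bought. The C11 ketone is β to the lactone oxygen O5 and α to the epimerisable C10, so base opens ring C by E1cB elimination and scrambles C10; the ketone must therefore appear last and without base. Ring A holds the amide N22–C28 next to the adjacent stereocentres C27 and C3, with C10 four atoms from N22 (N22–C14–C13–C11–C10). This is exactly the pattern left by the [3,3] rearrangement of a 1-acyl-2-alkenylpyrrolidine, in which C27–C3 forms and N22–C10 breaks.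

## Retrosynthesis

**C11 ketone and side lactone (37 ⇐ 36 ⇐ 35 ⇐ 34).** No skeletal bond is cut at first: the C11 ketone of 37 is traced to the carbinol 36, because the β-acyloxy ketone should not meet base. The side lactone of 36 is then opened at O21–C19 to the 1,4-diol of triol 35, which comes from the tris-silyl ether 34 in one deprotection. Carrying C15–C19 as a protected diol is preferred to building it late from a C14 aldehyde, which would be an epimerisable α-amido aldehyde on a hindered polycycle. The forward steps must oxidise a primary alcohol in the presence of two secondary ones and must not move the ring C acyl group to the free C11 hydroxyl.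

**Ring C (34 ⇐ 32 ⇐ 31 ⇐ 30 ⇐ 28 ⇐ 27).** C8–C10 is cut as a C8=C10 double bond (butenolide 32) and O5–C6 as an ester, which leads to the α-acyloxy ketone 31 and, through alcohol 30, to the syn-diol 28 of the E-olefin 27. Opening a C4/C10 epoxide with a propionate nucleophile at C10 looks shorter, but it asks for backside attack on a trans-epoxide of a nine-membered ring, where the backside points into the ring, and at the carbon that the C11 oxygen deactivates. The chosen sequence needs only reagents that approach from outside (OsO4, hydride) and one intramolecular olefination. It asks the forward chemistry for face selectivity in the osmylation (sets C4), for discrimination of two secondary hydroxyls, and for hydrogen delivery to C10 from the convex face of the butenolide.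

**Ring B (27 ⇐ 26 ⇐ 25 ⇐ 24).** The N22–C23 bond is cut, which leaves a secondary lactam with a four-carbon chain on C27 ending in a leaving group (mesylate 26, from alcohol 25 and PMB ether 24). Cutting here instead of at C26–C27 keeps the whole C23–C28 unit as one simple acyl group in the key step. The forward reaction is a 7-exo-tet N-alkylation that must win over O-alkylation.

**Ring A, the key cut (24 ⇐ 22).** Reconnecting N22 to C10 and cutting C27–C3 turns the nine-membered E-olefinic lactam 24 into the N-acyl trans-2,5-disubstituted pyrrolidine 22 with a Z-butenyl group on C10. Against a lactamisation or an olefin-forming closure of ring A, this cut replaces a medium-ring cyclisation by a ring expansion through a six-membered transition state and sets C27 and C3 together. The precursor is much simpler: one ring, its stereocentres from the chiral pool, and an achiral acyl chain. The forward step must go through the chair with C11 equatorial and with a Z enolate.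

**Amide and acyl chain (22 ⇐ 18 + 20; 20 ⇐ 19).** The N22–C28 amide is cut to pyrrolidine 18 and 6-(PMB-oxy)hexanoic acid 20, which comes from ε-caprolactone 19 in one operation. The forward acylation has to cope with a hindered amine.

**C10 substituent (18 ⇐ 16 ⇐ 15 ⇐ 10 + 14; 10 ⇐ 9).** The C10–C4 bond is cut to an N-acyliminium ion, made from carbamate 9 by anodic methoxylation (N,O-acetal 10), and a butynyl donor 14 made from but-1-yne 11; the alkyne 15 is the source of the Z olefin 16. An alkyne is chosen over a Z-alkenyl metal because its geometry is made cleanly afterwards. The forward addition must come anti to the C11 silyloxy group and to the C14 substituent, which lie on the same face because the starting amino acid is the cis isomer.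

**Side chain (9 ⇐ 8 ⇐ 7 ⇐ 3 + 5; 3 ⇐ 2 ⇐ 1; 5 ⇐ 4).** C15–C16 is cut to the Weinreb amide 3 (from ester 2 and hydroxyproline derivative 1) and the Grignard reagent of bromide 5, which carries C17 from the commercial bromo alcohol 4. A ketone (7) is chosen as the intermediate because its Felkin–Anh reduction gives the 15S carbinol 8, whereas direct addition of a carbon nucleophile to a C15 aldehyde would favour 15R.

## Roads not taken

**Alternative 1: ring-closing Barbier allylation with lactonisation in the same step.** The cut is C4–C10 together with O5–C6. In the forward step, divalent chromium (CrCl2) would turn the Z 2-(bromomethyl)enoate of the open-chain aldehyde A1 into an allylchromium species that attacks the C4 aldehyde through C10; the alkoxide then closes ring C to the α-methylene lactone A2. In economy around ring C this road is better than the chosen one: one step does what steps 18–22 do here, and C8 would follow by hydrogenation and equilibration. Its weak points lie elsewhere. Ring A is closed by C–C bond formation from a flexible chain, the C4/C10 relationship comes from a transition state inside the forming medium ring and cannot be corrected afterwards, and A1 must already hold ring B with the adjacent C27/C3 pair, built by acyclic stereocontrol. The chosen plan sets against the shorter lactone work a ring A formation that is a rearrangement through a chair and a C27/C3 pair that comes from one stereocentre of the chiral pool.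

**Alternative 2: Ueno–Stork radical annulation of the fused lactone.** The cut is C8–C10. Bu3SnH would generate the C8 radical of bromoacetal A3, which adds 5-exo to C10 of the ring silyl enol ether; the C11 radical takes hydrogen and gives the lactol ether A4. As a tactic for ring C this is at least as reliable as the olefination and reduction used here: the cis fusion is kinetic, there is no face question at C10, and the C11 oxygen stays in place. As a strategy it is incomplete, because it presupposes ring A with C27 and C3. It also needs a regio-defined C10=C11 silyl enol ether next to a C4 oxygen (the parent β-hydroxy ketone eliminates easily), stoichiometric tin, a later oxidation of the lactol ether and an equilibration at C8. The chosen plan offers a solution for ring A and tin-free steps; Alternative 2 would remain a possible replacement for steps 19–22 only.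

**Alternative 3: nitroketone ring enlargement from six to nine.** The cut is the amide N22–C28, with the C28–C11 bond present in the precursor. The primary amine on C14 of nitroketone A5 would add to the C28 ketone, and fragmentation with loss of the nitronate would give the nine-membered lactam nitronate A6. Its merit is real: C3, C4, C8, C10 and C27 would be set on a cyclohexane, where relative control is easiest, and the nitronate is a direct precursor of the C11 ketone. In this respect it is better than the chosen plan, which has to create C4, C10 and C8 on the medium ring. Against it, ring C is carried through basic steps as a β-acyloxy nitro compound and nitronate, the same elimination-prone array that the chosen plan unveils only in the last step. The C14 stereocentre and the quaternary nitro carbon of A5 must be made without an obvious control element. Ring B and the side lactone are still to be built on a secondary lactam. The chosen plan sets against the easier ring C stereochemistry a C14/C15/C17 unit taken intact from the chiral pool and a ketone that never meets base.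

Key step: step 14

## Route

Step 1
Reactants: 1 N-Boc-cis-4-hydroxy-L-proline methyl ester
Product: 2 1-tert-butyl 2-methyl (2S,4S)-4-(tert-butyldiphenylsilyloxy)pyrrolidine-1,2-dicarboxylate
Conditions: t-BuPh2SiCl, imidazole, DMF, rt
Reagents that add atoms: tert-butyl(chloro)diphenylsilane, CC(C)(C)[Si](Cl)(c1ccccc1)c1ccccc1
Why: Imidazole-mediated silylation of the secondary alcohol; the bulky, robust TBDPS ether on the future C11 later shields one face of C10 and the neighbouring C10 hydroxyl.

Step 2
Reactants: 2 silyl ether ester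
Product: 3 tert-butyl (2S,4S)-4-(tert-butyldiphenylsilyloxy)-2-[methoxy(methyl)carbamoyl]pyrrolidine-1-carboxylate
Conditions: MeNH(OMe)·HCl, i-PrMgCl, THF, −20 °C
Reagents that add atoms: N,O-dimethylhydroxylamine hydrochloride, CNOC.Cl
Why: Ester aminolysis by the chloromagnesium amide of N,O-dimethylhydroxylamine (Weinreb amide formation); the low-temperature, non-enolising conditions preserve C14.

Step 3
Reactants: 4 (R)-3-bromo-2-methylpropan-1-ol
Product: 5 [(2R)-3-bromo-2-methylpropoxy](tert-butyl)dimethylsilane
Conditions: t-BuMe2SiCl, imidazole, CH2Cl2, rt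
Reagents that add atoms: tert-butyl(chloro)dimethylsilane, CC(C)(C)[Si](C)(C)Cl
Why: Standard silylation; the chiral-pool centre becomes C17 (17S once the CH2Br carbon is C16 and the CH2O carbon is C19).

Step 4
Reactants: 5 silyl-protected bromide; 3 Weinreb amide
Product: 7 tert-butyl (2S,4S)-2-[(3S)-4-(tert-butyldimethylsilyloxy)-3-methylbutanoyl]-4-(tert-butyldiphenylsilyloxy)pyrrolidine-1-carboxylate, via Grignard reagent 6 (not isolated)
Conditions: Mg, I2 (cat.), THF, 40 °C; then 3, THF, 0 °C
Reagents that add atoms: none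
Why: Grignard formation and acyl substitution on the Weinreb amide form the C15–C16 bond; the chelated tetrahedral intermediate stops at the ketone and leaves C14 untouched.

Step 5
Reactants: 7 C15 ketone
Product: 8 tert-butyl (2S,4S)-2-[(1S,3S)-4-(tert-butyldimethylsilyloxy)-1-hydroxy-3-methylbutyl]-4-(tert-butyldiphenylsilyloxy)pyrrolidine-1-carboxylate
Conditions: LiBH(s-Bu)3, THF, −78 °C
Reagents that add atoms: none
Why: Felkin–Anh reduction by a bulky hydride: with the carbamate nitrogen anti to the incoming hydride and the C16 chain beside the small C14–H, the 15S carbinol should predominate.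

Step 6
Reactants: 8 C15 alcohol
Product: 9 tert-butyl (2S,4S)-2-[(1S,3S)-1,4-bis(tert-butyldimethylsilyloxy)-3-methylbutyl]-4-(tert-butyldiphenylsilyloxy)pyrrolidine-1-carboxylate
Conditions: t-BuMe2SiOTf, 2,6-lutidine, CH2Cl2, −78 → 0 °C
Reagents that add atoms: tert-butyldimethylsilyl trifluoromethanesulfonate, CC(C)(C)[Si](C)(C)OS(=O)(=O)C(F)(F)F
Why: Silyl triflate silylation of a hindered secondary alcohol.

Step 7
Reactants: 9 tris-silyl carbamate
Product: 10 tert-butyl (3S,5S)-5-[(1S,3S)-1,4-bis(tert-butyldimethylsilyloxy)-3-methylbutyl]-3-(tert-butyldiphenylsilyloxy)-2-methoxypyrrolidine-1-carboxylate (both C10 epimers)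
Conditions: graphite anode, Pt cathode, Et4NOTs, MeOH, 0 °C, constant current
Reagents that add atoms: methanol, CO
Why: Shono anodic α-methoxylation of the carbamate; the N-acyliminium ion forms at the less substituted α-carbon C10 (CH2) and not at the C14 methine, and both C10 epimers converge in step 9.

Step 8
Reactants: 11 but-1-yne
Product: 14 potassium (but-1-yn-1-yl)trifluoroborate, via but-1-ynyllithium 12 (not isolated), via lithium butynyltrimethoxyborate 13 (not isolated)
Conditions: n-BuLi, THF, −78 °C; B(OMe)3, −78 → −20 °C; aq KHF2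
Reagents that add atoms: trimethyl borate, COB(OC)OC; potassium hydrogen difluoride, [K+].F.[F-]
Why: Deprotonation of the terminal alkyne, borylation and fluoride exchange (standard preparation of potassium alkynyltrifluoroborates) turn gaseous but-1-yne into a weighable alkynyl donor.

Step 9
Reactants: 10 N,O-acetal; 14 potassium butynyltrifluoroborate
Product: 15 tert-butyl (2R,3S,5S)-2-(but-1-yn-1-yl)-3-(tert-butyldiphenylsilyloxy)-5-[(1S,3S)-1,4-bis(tert-butyldimethylsilyloxy)-3-methylbutyl]pyrrolidine-1-carboxylate
Conditions: BF3·OEt2, CH2Cl2, −78 → 0 °C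
Reagents that add atoms: none
Why: BF3 ionises the N,O-acetal to the N-acyliminium ion, which is alkynylated by the trifluoroborate (N-acyliminium alkynylation, C10–C4 bond); attack comes anti to the adjacent C11 silyloxy group and anti to the C14 side chain, which share one face, and sets 10R.

Step 10
Reactants: 15 alkynylpyrrolidine
Product: 16 tert-butyl (2R,3S,5S)-2-[(1Z)-but-1-en-1-yl]-3-(tert-butyldiphenylsilyloxy)-5-[(1S,3S)-1,4-bis(tert-butyldimethylsilyloxy)-3-methylbutyl]pyrrolidine-1-carboxylate
Conditions: H2 (1 atm), Pd/CaCO3 poisoned with Pb(OAc)2 (Lindlar catalyst), quinoline, EtOAc, rt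
Reagents that add atoms: none
Why: Lindlar semihydrogenation (syn addition of H2) gives the Z olefin that the key step needs for the C3 configuration.

Step 11
Reactants: 16 Z-alkenyl carbamate
Product: 18 (2R,3S,5S)-2-[(1Z)-but-1-en-1-yl]-3-(tert-butyldiphenylsilyloxy)-5-[(1S,3S)-1,4-bis(tert-butyldimethylsilyloxy)-3-methylbutyl]pyrrolidine, via trimethylsilyl carbamate 17 (not isolated)
Conditions: Me3SiOTf, 2,6-lutidine, CH2Cl2, 0 °C; then MeOH
Reagents that add atoms: none
Why: Silyl-triflate-mediated Boc cleavage through the silyl carbamate, which loses CO2 on methanolysis; unlike protic acid it spares the silyl ethers and the Z olefin.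

Step 12
Reactants: 19 ε-caprolactone
Product: 20 6-(4-methoxybenzyloxy)hexanoic acid
Conditions: KOH, 4-methoxybenzyl chloride, toluene, reflux; then aq HCl
Reagents that add atoms: 4-methoxybenzyl chloride, COc1ccc(CCl)cc1; potassium hydroxide, [K+].[OH-]
Why: Saponification of the lactone and Williamson etherification of the resulting alkoxide in one pot give the protected hydroxy acid after acidification.

Step 13
Reactants: 20 6-(4-methoxybenzyloxy)hexanoic acid; 18 pyrrolidine
Product: 22 1-[(2R,3S,5S)-2-[(1Z)-but-1-en-1-yl]-3-(tert-butyldiphenylsilyloxy)-5-[(1S,3S)-1,4-bis(tert-butyldimethylsilyloxy)-3-methylbutyl]pyrrolidin-1-yl]-6-(4-methoxybenzyloxy)hexan-1-one, via acid chloride 21 (not isolated)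
Conditions: (COCl)2, DMF (cat.), CH2Cl2, 0 °C; then 18, Et3N, DMAP (cat.), CH2Cl2, 0 → 40 °C
Reagents that add atoms: none
Why: Acid chloride formation and N-acylation (N22–C28 bond); the acid chloride with DMAP is chosen because the trans-2,5-disubstituted amine is hindered.

Step 14
Reactants: 22 N-acyl-2-(Z-butenyl)pyrrolidine
Product: 24 (3S,4S,5E,7S,9S)-9-[(1S,3S)-1,4-bis(tert-butyldimethylsilyloxy)-3-methylbutyl]-7-(tert-butyldiphenylsilyloxy)-4-ethyl-3-[4-(4-methoxybenzyloxy)butyl]-1-azacyclonon-5-en-2-one, via lithium Z enolate 23 (not isolated)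
Conditions: LiN(SiMe3)2, toluene, 110 °C
Reagents that add atoms: none
Why: LiN(SiMe3)2 deprotonates C27 to the Z(O) lithium enolate 23, and on heating the N22–C10 σ bond, the enolate π bond and the butenyl π bond reorganise in a concerted suprafacial [3,3] shift; this is the amide-enolate aza-Claisen rearrangement, the nitrogen analogue of the Ireland–Claisen rearrangement, known for 1-acyl-2-alkenyl azacycles. Ring A is not closed end to end: it arises by four-atom ring expansion of the pyrrolidine, C27–C3 forming while N22–C10 breaks inside a six-membered chair. C27 is set by the enolate geometry (C26 chain equatorial) and C3 by the Z olefin geometry (ethyl axial), so their relative configuration follows from the chair. Their absolute configuration is relayed from C10 (R), because the chair with C11 equatorial on C10 presents only one face of the allyl unit to the enolate. The same equatorial C11 makes the new C4=C10 olefin E and leaves the lactam transoid, with N–H on the side of C27 as ring B will need. The step needs chair over boat and C11 equatorial over axial; the N22–C10 bond shared by the pyrrolidine and the chair, and the C14 and C11 substituents on the face away from the butenyl group, should secure both. The change from an enolate to a resonance-stabilised lithium amidate, with loss of the allylic C–N bond, drives the shift and makes it irreversible.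

Step 15
Reactants: 24 nine-membered lactam PMB ether
Product: 25 the corresponding 3-(4-hydroxybutyl) lactam (C23 primary alcohol)
Conditions: DDQ, CH2Cl2/H2O, 0 °C → rt
Reagents that add atoms: none
Why: Oxidative PMB cleavage by DDQ (benzylic hydride abstraction, hydrolysis of the oxocarbenium ion); silyl ethers, lactam and olefin are inert.

Step 16
Reactants: 25 primary alcohol
Product: 26 the corresponding C23 methanesulfonate
Conditions: MeSO2Cl, Et3N, CH2Cl2, 0 °C
Reagents that add atoms: methanesulfonyl chloride, CS(=O)(=O)Cl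
Why: Mesylation of the primary alcohol; the lactam N–H is not sulfonylated by an amine base.

Step 17
Reactants: 26 mesylate
Product: 27 (2S,4S,5E,7S,8S)-2-[(1S,3S)-1,4-bis(tert-butyldimethylsilyloxy)-3-methylbutyl]-4-(tert-butyldiphenylsilyloxy)-7-ethyl-1-azabicyclo[6.4.1]tridec-5-en-13-one (rings A and B)
Conditions: NaH, THF, 0 → 50 °C, high dilution
Reagents that add atoms: none
Why: Intramolecular N-alkylation of the sodium amidate (7-exo-tet) forms N22–C23 and closes ring B; the transoid lactam from step 14 has nitrogen, not oxygen, on the side of the C27 chain, and dilution suppresses oligomers.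

Step 18
Reactants: 27 bicyclic E-olefin
Product: 28 the (4S,10R)-4,10-diol of 27 (both hydroxyls added syn; other centres unchanged)
Conditions: OsO4 (cat.), N-methylmorpholine N-oxide, acetone/H2O, rt
Reagents that add atoms: osmium tetroxide (catalytic oxygen carrier), O=[Os](=O)(=O)=O; N-methylmorpholine N-oxide, C[N+]1([O-])CCOCC1; water, O
Why: Upjohn syn-dihydroxylation of the strained E olefin; OsO4 should add to the peripheral face of the conformer that has the C11–O bond near the olefin plane and C13 anti (Kishi's empirical rule, new C10–O erythro to C11–O), which fixes 4S; the C10 carbinol configuration is lost in step 20.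

Step 19
Reactants: 28 diol; 29 2-(diethoxyphosphoryl)propanoic acid
Product: 30 the C4 2-(diethoxyphosphoryl)propanoate of 28 (C10 hydroxyl free; both epimers at the phosphonate carbon)
Conditions: EDC·HCl, DMAP (cat.), CH2Cl2, −10 → 0 °C
Reagents that add atoms: none
Why: Steglich esterification with retention at C4; O4 should react first because the C10 hydroxyl is flanked by the C11 TBDPS ether and by a second oxygen-bearing carbon.

Step 20
Reactants: 30 hydroxy ester
Product: 31 the C10 ketone of 30 (α-acyloxy ketone)
Conditions: Dess–Martin periodinane, CH2Cl2, rt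
Reagents that add atoms: none
Why: Dess–Martin oxidation of the remaining secondary alcohol under neutral conditions, without acyl migration or epimerisation at C4.

Step 21
Reactants: 31 keto phosphonate
Product: 32 butenolide: ring C closed with a C8=C10 double bond and C8 methyl (4S)
Conditions: LiCl, DBU, MeCN, rt
Reagents that add atoms: none
Why: Intramolecular Horner–Wadsworth–Emmons olefination under Masamune–Roush conditions forms C8=C10 and closes ring C (five-ring closure onto the ketone); the mild base limits epimerisation at C4.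

Step 22
Reactants: 32 butenolide
Product: 34 cis-fused saturated lactone with C3 C4 C8 C10 C27 as in the target and silyl ethers at O11 O15 O19, via C8-epimeric lactone 33 (not isolated)
Conditions: NiCl2·6H2O, NaBH4, MeOH/THF, −30 → 0 °C; then NaOMe (cat.), MeOH, rt
Reagents that add atoms: none
Why: Nickel boride conjugate reduction of an α-methylbutenolide, as used for Stemona lactones; hydrogen reaches C10 from the convex face, syn to H4 and away from C3 and ring A, giving the cis fusion. The first-formed C8 epimer 33 is equilibrated by methoxide to the isomer with the methyl group on the convex face, trans to C11.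

Step 23
Reactants: 34 tris-silyl ether
Product: 35 triol (free hydroxyls at C11 C15 C19; ring C intact)
Conditions: HF·pyridine, THF, 0 °C → rt
Reagents that add atoms: none
Why: Fluoride cleavage of all three silyl ethers; acidic HF·pyridine is preferred to basic Bu4NF so that no alkoxide moves the ring C acyl group from O5 to the freed C11 hydroxyl.

Step 24
Reactants: 35 triol
Product: 36 C11 carbinol with both lactones in place (side lactone C15–C19 closed)
Conditions: TEMPO (cat.), PhI(OAc)2, CH2Cl2, rt
Reagents that add atoms: none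
Why: TEMPO/PhI(OAc)2 oxidises the primary C19 alcohol selectively; the aldehyde is trapped by the C15 hydroxyl as a lactol that is oxidised on to the lactone (oxidative lactonisation of a 1,4-diol), while the hindered C11 carbinol reacts more slowly.

Step 25
Reactants: 36 hydroxy bis-lactone
Product: 37 target compound CNP0311700.3
Conditions: Dess–Martin periodinane, CH2Cl2, rt
Reagents that add atoms: none
Why: Dess–Martin oxidation of C11 under non-basic conditions as the last step, so that the β-acyloxy ketone never meets base (no E1cB opening of ring C, no epimerisation at C10).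

## Compound list

1 | N-Boc-cis-4-hydroxy-L-proline methyl ester, 1-tert-butyl 2-methyl (2S,4S)-4-hydroxypyrrolidine-1,2-dicarboxylate | COC(=O)[C@@H]1C[C@H](O)CN1C(=O)OC(C)(C)C | starting material
2 | 1-tert-butyl 2-methyl (2S,4S)-4-(tert-butyldiphenylsilyloxy)pyrrolidine-1,2-dicarboxylate | COC(=O)[C@@H]1C[C@H](O[Si](c2ccccc2)(c2ccccc2)C(C)(C)C)CN1C(=O)OC(C)(C)C | intermediate
3 | tert-butyl (2S,4S)-4-(tert-butyldiphenylsilyloxy)-2-[methoxy(methyl)carbamoyl]pyrrolidine-1-carboxylate | CON(C)C(=O)[C@@H]1C[C@H](O[Si](c2ccccc2)(c2ccccc2)C(C)(C)C)CN1C(=O)OC(C)(C)C | intermediate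
4 | (R)-3-bromo-2-methylpropan-1-ol | OC[C@@H](C)CBr | starting material
5 | [(2R)-3-bromo-2-methylpropoxy](tert-butyl)dimethylsilane | CC(C)(C)[Si](C)(C)OC[C@@H](C)CBr | intermediate
6 | [(2R)-3-(tert-butyldimethylsilyloxy)-2-methylpropyl]magnesium bromide | CC(C)(C)[Si](C)(C)OC[C@@H](C)C[Mg]Br | intermediate
7 | tert-butyl (2S,4S)-2-[(3S)-4-(tert-butyldimethylsilyloxy)-3-methylbutanoyl]-4-(tert-butyldiphenylsilyloxy)pyrrolidine-1-carboxylate | CC(C)(C)[Si](C)(C)OC[C@@H](C)CC(=O)[C@@H]1C[C@H](O[Si](c2ccccc2)(c2ccccc2)C(C)(C)C)CN1C(=O)OC(C)(C)C | intermediate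
8 | tert-butyl (2S,4S)-2-[(1S,3S)-4-(tert-butyldimethylsilyloxy)-1-hydroxy-3-methylbutyl]-4-(tert-butyldiphenylsilyloxy)pyrrolidine-1-carboxylate | CC(C)(C)[Si](C)(C)OC[C@@H](C)C[C@H](O)[C@@H]1C[C@H](O[Si](c2ccccc2)(c2ccccc2)C(C)(C)C)CN1C(=O)OC(C)(C)C | intermediate
9 | tert-butyl (2S,4S)-2-[(1S,3S)-1,4-bis(tert-butyldimethylsilyloxy)-3-methylbutyl]-4-(tert-butyldiphenylsilyloxy)pyrrolidine-1-carboxylate | CC(C)(C)[Si](C)(C)OC[C@@H](C)C[C@H](O[Si](C)(C)C(C)(C)C)[C@@H]1C[C@H](O[Si](c2ccccc2)(c2ccccc2)C(C)(C)C)CN1C(=O)OC(C)(C)C | intermediate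
10 | tert-butyl (3S,5S)-5-[(1S,3S)-1,4-bis(tert-butyldimethylsilyloxy)-3-methylbutyl]-3-(tert-butyldiphenylsilyloxy)-2-methoxypyrrolidine-1-carboxylate (both C10 epimers) | CC(C)(C)[Si](C)(C)OC[C@@H](C)C[C@H](O[Si](C)(C)C(C)(C)C)[C@@H]1C[C@H](O[Si](c2ccccc2)(c2ccccc2)C(C)(C)C)C(OC)N1C(=O)OC(C)(C)C | intermediate
11 | but-1-yne | CCC#C | starting material
12 | but-1-yn-1-yllithium | CCC#C[Li] | intermediate
13 | lithium (but-1-yn-1-yl)trimethoxyborate | CCC#C[B-](OC)(OC)OC.[Li+] | intermediate
14 | potassium (but-1-yn-1-yl)trifluoroborate | CCC#C[B-](F)(F)F.[K+] | intermediate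
15 | tert-butyl (2R,3S,5S)-2-(but-1-yn-1-yl)-3-(tert-butyldiphenylsilyloxy)-5-[(1S,3S)-1,4-bis(tert-butyldimethylsilyloxy)-3-methylbutyl]pyrrolidine-1-carboxylate | CC(C)(C)[Si](C)(C)OC[C@@H](C)C[C@H](O[Si](C)(C)C(C)(C)C)[C@@H]1C[C@H](O[Si](c2ccccc2)(c2ccccc2)C(C)(C)C)[C@@H](C#CCC)N1C(=O)OC(C)(C)C | intermediate
16 | tert-butyl (2R,3S,5S)-2-[(1Z)-but-1-en-1-yl]-3-(tert-butyldiphenylsilyloxy)-5-[(1S,3S)-1,4-bis(tert-butyldimethylsilyloxy)-3-methylbutyl]pyrrolidine-1-carboxylate | CC(C)(C)[Si](C)(C)OC[C@@H](C)C[C@H](O[Si](C)(C)C(C)(C)C)[C@@H]1C[C@H](O[Si](c2ccccc2)(c2ccccc2)C(C)(C)C)[C@@H](/C=C\CC)N1C(=O)OC(C)(C)C | intermediate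
17 | trimethylsilyl carbamate of pyrrolidine 18 (N–CO2SiMe3) | CC(C)(C)[Si](C)(C)OC[C@@H](C)C[C@H](O[Si](C)(C)C(C)(C)C)[C@@H]1C[C@H](O[Si](c2ccccc2)(c2ccccc2)C(C)(C)C)[C@@H](/C=C\CC)N1C(=O)O[Si](C)(C)C | intermediate
18 | (2R,3S,5S)-2-[(1Z)-but-1-en-1-yl]-3-(tert-butyldiphenylsilyloxy)-5-[(1S,3S)-1,4-bis(tert-butyldimethylsilyloxy)-3-methylbutyl]pyrrolidine | CC(C)(C)[Si](C)(C)OC[C@@H](C)C[C@H](O[Si](C)(C)C(C)(C)C)[C@@H]1C[C@H](O[Si](c2ccccc2)(c2ccccc2)C(C)(C)C)[C@@H](/C=C\CC)N1 | intermediate
19 | ε-caprolactone (oxepan-2-one) | O=C1CCCCCO1 | starting material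
20 | 6-(4-methoxybenzyloxy)hexanoic acid | COc1ccc(COCCCCCC(O)=O)cc1 | intermediate
21 | 6-(4-methoxybenzyloxy)hexanoyl chloride | COc1ccc(COCCCCCC(Cl)=O)cc1 | intermediate
22 | 1-[(2R,3S,5S)-2-[(1Z)-but-1-en-1-yl]-3-(tert-butyldiphenylsilyloxy)-5-[(1S,3S)-1,4-bis(tert-butyldimethylsilyloxy)-3-methylbutyl]pyrrolidin-1-yl]-6-(4-methoxybenzyloxy)hexan-1-one (key-step precursor) | CC(C)(C)[Si](C)(C)OC[C@@H](C)C[C@H](O[Si](C)(C)C(C)(C)C)[C@@H]1C[C@H](O[Si](c2ccccc2)(c2ccccc2)C(C)(C)C)[C@@H](/C=C\CC)N1C(=O)CCCCCOCc1ccc(OC)cc1 | intermediate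
23 | lithium Z(O) enolate of amide 22 (C27=C28–OLi) | CC(C)(C)[Si](C)(C)OC[C@@H](C)C[C@H](O[Si](C)(C)C(C)(C)C)[C@@H]1C[C@H](O[Si](c2ccccc2)(c2ccccc2)C(C)(C)C)[C@@H](/C=C\CC)N1/C(O[Li])=C/CCCCOCc1ccc(OC)cc1 | intermediate
24 | (3S,4S,5E,7S,9S)-9-[(1S,3S)-1,4-bis(tert-butyldimethylsilyloxy)-3-methylbutyl]-7-(tert-butyldiphenylsilyloxy)-4-ethyl-3-[4-(4-methoxybenzyloxy)butyl]-1-azacyclonon-5-en-2-one (key-step product) | O=C1N[C@H]([C@@H](O[Si](C)(C)C(C)(C)C)C[C@H](C)CO[Si](C)(C)C(C)(C)C)C[C@H](O[Si](c2ccccc2)(c2ccccc2)C(C)(C)C)/C=C/[C@H](CC)[C@@H]1CCCCOCc1ccc(OC)cc1 | intermediate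
25 | 3-(4-hydroxybutyl) analogue of lactam 24 (C23 alcohol) | O=C1N[C@H]([C@@H](O[Si](C)(C)C(C)(C)C)C[C@H](C)CO[Si](C)(C)C(C)(C)C)C[C@H](O[Si](c2ccccc2)(c2ccccc2)C(C)(C)C)/C=C/[C@H](CC)[C@@H]1CCCCO | intermediate
26 | C23 methanesulfonate of alcohol 25 | O=C1N[C@H]([C@@H](O[Si](C)(C)C(C)(C)C)C[C@H](C)CO[Si](C)(C)C(C)(C)C)C[C@H](O[Si](c2ccccc2)(c2ccccc2)C(C)(C)C)/C=C/[C@H](CC)[C@@H]1CCCCOS(C)(=O)=O | intermediate
27 | (2S,4S,5E,7S,8S)-2-[(1S,3S)-1,4-bis(tert-butyldimethylsilyloxy)-3-methylbutyl]-4-(tert-butyldiphenylsilyloxy)-7-ethyl-1-azabicyclo[6.4.1]tridec-5-en-13-one (rings A and B, C4=C10 E olefin) | CC[C@H]1/C=C/[C@@H](O[Si](c3ccccc3)(c3ccccc3)C(C)(C)C)C[C@@H]([C@@H](O[Si](C)(C)C(C)(C)C)C[C@H](C)CO[Si](C)(C)C(C)(C)C)N2CCCC[C@@H]1C2=O | intermediate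
28 | (4S,10R)-4,10-diol of 27 (syn-diol; target numbering) | CC[C@H]1[C@H](O)[C@@H](O)[C@@H](O[Si](c3ccccc3)(c3ccccc3)C(C)(C)C)C[C@@H]([C@@H](O[Si](C)(C)C(C)(C)C)C[C@H](C)CO[Si](C)(C)C(C)(C)C)N2CCCC[C@@H]1C2=O | intermediate
29 | 2-(diethoxyphosphoryl)propanoic acid (racemic) | CCOP(=O)(OCC)C(C)C(O)=O | starting material
30 | C4 2-(diethoxyphosphoryl)propanoate of diol 28 (C10 hydroxyl free) | CC[C@H]1[C@H](OC(=O)C(C)P(=O)(OCC)OCC)[C@@H](O)[C@@H](O[Si](c3ccccc3)(c3ccccc3)C(C)(C)C)C[C@@H]([C@@H](O[Si](C)(C)C(C)(C)C)C[C@H](C)CO[Si](C)(C)C(C)(C)C)N2CCCC[C@@H]1C2=O | intermediate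
31 | C10 ketone of 30 (α-acyloxy ketone, 4S) | CC[C@H]1[C@H](OC(=O)C(C)P(=O)(OCC)OCC)C(=O)[C@@H](O[Si](c3ccccc3)(c3ccccc3)C(C)(C)C)C[C@@H]([C@@H](O[Si](C)(C)C(C)(C)C)C[C@H](C)CO[Si](C)(C)C(C)(C)C)N2CCCC[C@@H]1C2=O | intermediate
32 | butenolide (ring C with C8=C10, 4S) | CC[C@H]1[C@@H]2OC(=O)C(C)=C2[C@@H](O[Si](c3ccccc3)(c3ccccc3)C(C)(C)C)C[C@@H]([C@@H](O[Si](C)(C)C(C)(C)C)C[C@H](C)CO[Si](C)(C)C(C)(C)C)N2CCCC[C@@H]1C2=O | intermediate
33 | C8 epimer of lactone 34 (methyl cis to C11) | CC[C@H]1[C@@H]2OC(=O)[C@H](C)[C@@H]2[C@@H](O[Si](c3ccccc3)(c3ccccc3)C(C)(C)C)C[C@@H]([C@@H](O[Si](C)(C)C(C)(C)C)C[C@H](C)CO[Si](C)(C)C(C)(C)C)N2CCCC[C@@H]1C2=O | intermediate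
34 | cis-fused saturated lactone, C3 C4 C8 C10 C14 C15 C17 C27 as in 37, O11 TBDPS, O15 and O19 TBS | CC[C@H]1[C@@H]2OC(=O)[C@@H](C)[C@@H]2[C@@H](O[Si](c3ccccc3)(c3ccccc3)C(C)(C)C)C[C@@H]([C@@H](O[Si](C)(C)C(C)(C)C)C[C@H](C)CO[Si](C)(C)C(C)(C)C)N2CCCC[C@@H]1C2=O | intermediate
35 | triol (C11, C15, C19 hydroxyls; ring C lactone intact) | CC[C@H]1[C@@H]2OC(=O)[C@@H](C)[C@@H]2[C@@H](O)C[C@@H]([C@@H](O)C[C@H](C)CO)N2CCCC[C@@H]1C2=O | intermediate
36 | C11 carbinol of the target (both lactones closed, 11S hydroxyl) | CC[C@H]1[C@@H]2OC(=O)[C@@H](C)[C@@H]2[C@@H](O)C[C@@H]([C@@H]2C[C@H](C)C(=O)O2)N2CCCC[C@@H]1C2=O | intermediate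
37 | CNP0311700.3 (3R,4S,8S,10S,14S,15S,17S,27S; target numbering) | CC[C@H]1[C@@H]2OC(=O)[C@@H](C)[C@@H]2C(=O)C[C@@H]([C@@H]2C[C@H](C)C(=O)O2)N2CCCC[C@@H]1C2=O | target

## Step count and least certain steps

Total: 25 steps. Longest linear sequence: 22 steps (1 → 37 through steps 1, 2, 4–7, 9–11, 13–25); steps 3, 8 and 12 prepare side fragments.

**Step 14 (key step).** The most likely failure is erosion of the chair preference in a very hindered amide: a boat-like array, or the chair with C11 axial, would give the C27/C3 epimers or the Z ring olefin, and slow enolisation at 110 °C would leave time for decomposition. The fallback changes the mechanism to the neutral ketene variant, which runs at 0 °C. It sets out from pyrrolidine 18, which is N-alkylated (4-methoxybenzyl bromide, K2CO3, MeCN) to the N-(4-methoxybenzyl)pyrrolidine F1. Acid chloride 21 with Me3Al and K2CO3 in CHCl3 at 0 °C would acylate the tertiary amine; the resulting acylammonium enolate rearranges through the same chair (zwitterionic aza-Claisen rearrangement) to the N-(4-methoxybenzyl) nine-membered lactam F2. (NH4)2Ce(NO3)6 in aqueous MeCN then removes both 4-methoxybenzyl groups, and the route is rejoined at alcohol 25.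

**Step 18.** The likely failure is osmylation on the other olefin face: the C11 centre favours the conformer with the silyloxy group inside, but the C3 centre favours the one with ethyl inside, and the two conformers expose opposite faces. The fallback accepts the other diol and inverts C4 later. It sets out from olefin 27; the same dihydroxylation would give the (4R,10S)-diol F3. Chloroacetic anhydride and pyridine acylate O4 to the chloroacetate F4; Dess–Martin oxidation gives the keto chloroacetate F5; thiourea with NaHCO3 in EtOH frees the (4R)-α-hydroxy ketone F6. A Mitsunobu esterification (PPh3, DIAD, acid 29) inverts C4 and rejoins the route at keto phosphonate 31.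

**Step 19.** The likely failure is loss of site selectivity, with acylation at O10 or at both hydroxyls, or acyl migration between O4 and O10 under DMAP. The fallback avoids the diol. It sets out from olefin 27: hydroboration with 9-BBN, which places boron on the olefin carbon next to the allylic oxygen, and NaOH/H2O2 give the C10 alcohol F7; Dess–Martin oxidation gives the C10 ketone F8. Kinetic enolisation towards the C4 methylene with KN(SiMe3)2 and oxidation with 2-(phenylsulfonyl)-3-phenyloxaziridine give the (4S)-α-hydroxy ketone F9. Esterification with acid 29 (EDC, DMAP) rejoins the route at 31. Should the hydroxylation deliver the 4R epimer instead, it is F6 and is esterified with inversion as described for step 18.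

**Step 17.** The likely failure is O-alkylation of the ambident amidate to a cyclic imidate, or elimination and intermolecular alkylation because the seven-ring closure is slow. The fallback forms the N22–C23 bond by reduction. It sets out from alcohol 25, which Dess–Martin periodinane oxidises to the aldehyde F10. With BF3·OEt2 in CH2Cl2 at −78 °C the lactam N–H adds to the aldehyde to give the cyclic N-acyl hemiaminal F11, whose N-acyliminium ion is reduced in the same flask by Et3SiH; the route is rejoined at bicyclic lactam 27. The olefin across the ring is a possible internal nucleophile here, which is why this is the fallback and not the first choice.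

## Further compounds

F1 | step 14 | N-(4-methoxybenzyl) derivative of pyrrolidine 18 | CC(C)(C)[Si](C)(C)OC[C@@H](C)C[C@H](O[Si](C)(C)C(C)(C)C)[C@@H]1C[C@H](O[Si](c2ccccc2)(c2ccccc2)C(C)(C)C)[C@@H](/C=C\CC)N1Cc1ccc(OC)cc1
F2 | step 14 | N-(4-methoxybenzyl) derivative of nine-membered lactam 24 | O=C1N(Cc2ccc(OC)cc2)[C@H]([C@@H](O[Si](C)(C)C(C)(C)C)C[C@H](C)CO[Si](C)(C)C(C)(C)C)C[C@H](O[Si](c2ccccc2)(c2ccccc2)C(C)(C)C)/C=C/[C@H](CC)[C@@H]1CCCCOCc1ccc(OC)cc1
F3 | step 18 | (4R,10S)-4,10-diol of 27 (diol from the other olefin face) | CC[C@H]1[C@@H](O)[C@H](O)[C@@H](O[Si](c3ccccc3)(c3ccccc3)C(C)(C)C)C[C@@H]([C@@H](O[Si](C)(C)C(C)(C)C)C[C@H](C)CO[Si](C)(C)C(C)(C)C)N2CCCC[C@@H]1C2=O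
F4 | step 18 | C4 chloroacetate of diol F3 | CC[C@H]1[C@@H](OC(=O)CCl)[C@H](O)[C@@H](O[Si](c3ccccc3)(c3ccccc3)C(C)(C)C)C[C@@H]([C@@H](O[Si](C)(C)C(C)(C)C)C[C@H](C)CO[Si](C)(C)C(C)(C)C)N2CCCC[C@@H]1C2=O
F5 | step 18 | C10 ketone of chloroacetate F4 | CC[C@H]1[C@@H](OC(=O)CCl)C(=O)[C@@H](O[Si](c3ccccc3)(c3ccccc3)C(C)(C)C)C[C@@H]([C@@H](O[Si](C)(C)C(C)(C)C)C[C@H](C)CO[Si](C)(C)C(C)(C)C)N2CCCC[C@@H]1C2=O
F6 | step 18 | (4R)-4-hydroxy-10-ketone (α-hydroxy ketone) | CC[C@H]1[C@@H](O)C(=O)[C@@H](O[Si](c3ccccc3)(c3ccccc3)C(C)(C)C)C[C@@H]([C@@H](O[Si](C)(C)C(C)(C)C)C[C@H](C)CO[Si](C)(C)C(C)(C)C)N2CCCC[C@@H]1C2=O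
F7 | step 19 | C10 alcohol from hydroboration of 27 (C4 methylene; C10 carbinol configuration immaterial) | CC[C@H]1CC(O)[C@@H](O[Si](c3ccccc3)(c3ccccc3)C(C)(C)C)C[C@@H]([C@@H](O[Si](C)(C)C(C)(C)C)C[C@H](C)CO[Si](C)(C)C(C)(C)C)N2CCCC[C@@H]1C2=O
F8 | step 19 | C10 ketone (C4 methylene) | CC[C@H]1CC(=O)[C@@H](O[Si](c3ccccc3)(c3ccccc3)C(C)(C)C)C[C@@H]([C@@H](O[Si](C)(C)C(C)(C)C)C[C@H](C)CO[Si](C)(C)C(C)(C)C)N2CCCC[C@@H]1C2=O
F9 | step 19 | (4S)-4-hydroxy-10-ketone (α-hydroxy ketone) | CC[C@H]1[C@H](O)C(=O)[C@@H](O[Si](c3ccccc3)(c3ccccc3)C(C)(C)C)C[C@@H]([C@@H](O[Si](C)(C)C(C)(C)C)C[C@H](C)CO[Si](C)(C)C(C)(C)C)N2CCCC[C@@H]1C2=O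
F10 | step 17 | C23 aldehyde of lactam 25 | O=C1N[C@H]([C@@H](O[Si](C)(C)C(C)(C)C)C[C@H](C)CO[Si](C)(C)C(C)(C)C)C[C@H](O[Si](c2ccccc2)(c2ccccc2)C(C)(C)C)/C=C/[C@H](CC)[C@@H]1CCCC=O
F11 | step 17 | cyclic N-acyl hemiaminal (C23 hydroxyl on ring B of 27) | CC[C@H]1/C=C/[C@@H](O[Si](c3ccccc3)(c3ccccc3)C(C)(C)C)C[C@@H]([C@@H](O[Si](C)(C)C(C)(C)C)C[C@H](C)CO[Si](C)(C)C(C)(C)C)N2C(O)CCC[C@@H]1C2=O
A1 | alternative 1 | open-chain C4 aldehyde with Z 2-(bromomethyl)enoate and C11 dioxolane | CC[C@@H](C=O)[C@@H]1CCCCN(C1=O)[C@@H](CC2(OCCO2)/C=C(\CBr)C(=O)OC)[C@@H]3C[C@H](C)C(=O)O3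
A2 | alternative 1 | α-methylene lactone of the C11 ketal | CC[C@H]1[C@@H]2OC(=O)C(=C)[C@@H]2C3(OCCO3)C[C@@H]([C@@H]4C[C@H](C)C(=O)O4)N5CCCC[C@@H]1C5=O
A3 | alternative 2 | C4 bromoacetal of the ring C10=C11 silyl enol ether | CC[C@H]1[C@H](OC(OCC)C(C)Br)/C=C(/O[Si](C)(C)C(C)(C)C)C[C@@H]([C@@H]3C[C@H](C)C(=O)O3)N4CCCC[C@@H]1C4=O
A4 | alternative 2 | lactol-ether-fused bicyclic lactam | CC[C@H]1[C@@H]2O[C@@H](OCC)[C@@H](C)[C@@H]2[C@H](O[Si](C)(C)C(C)(C)C)C[C@@H]([C@@H]3C[C@H](C)C(=O)O3)N4CCCC[C@@H]1C4=O
A5 | alternative 3 | 2-nitrocyclohexanone with fused lactone and C14 amino ester side chain | CC[C@H]1[C@@H]2OC(=O)[C@@H](C)[C@@H]2C(C[C@H](N)C(=O)OC)([N+](=O)[O-])C(=O)[C@H]1CCCC(OC)OC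
A6 | alternative 3 | nine-membered lactam potassium nitronate | CC[C@H]1[C@@H]2OC(=O)[C@@H](C)[C@@H]2C(=[N+]([O-])[O-])C[C@@H](C(=O)OC)NC(=O)[C@H]1CCCC(OC)OC.[K+]
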